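**Plan**

- Retrosynthesis: cut (1) the C6–O acyl bond of the vanillate; (2) the C6–C7 bond of the cycloheptene (aldehyde + allylsilane, with allylic transposition); (3) C9–C10 (γ-silyl allylboration of a C10 aldehyde); (4) C1–C10 and C5–C6 (conjugate addition / formaldehyde trapping on 4-hydroxy-4-isopropyl-2-methylcyclopentenone); (5) that enone back to 3-ethoxycyclopent-2-enone.
- Forward: the five-membered ring is present from the start and is decorated in the order C4, C15, C5/C6, C1/C10, C7–C9; the seven-membered ring is then closed by C6–C7; esterification and desilylation finish.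
- Stereochemistry: C4 from a Cu-catalysed enantioselective conjugate borylation; C5 and C1 by substrate relay (addition cis to O-4, trapping anti to C6); C10 and the transient C9–Si centre from a Felkin-controlled, anti-selective silyl-allylboration; C6 from the chair-like cyclisation transition state.
- Enabling feature: in the seven-membered ring the C6 carbinol is homoallylic to the C8=C9 trisubstituted olefin and C10 carries oxygen, i.e. C6(O)–C7H2–C8(CH3)=C9H–C10(O). This is the product pattern of SE2′ attack of a C9-silylated allylsilane (C7=C8) on a C6 aldehyde, and the C9-silyl/C10-oxy array is available in one step from a C10 aldehyde.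

Key step: step 13

Remark on locants: daucane locants are used throughout: C1 (quaternary, bears CH3 = C15), C2 (C=O), C3 (CH2), C4 (C(OH)iPr), C5 (ring-fusion CH), C6 (CH–O), C7 (CH2), C8 (C–CH3), C9 (=CH), C10 (CH–OH). β is the face of C15. The target is 4β,6α,10α-trihydroxydauc-8-en-2-one 6-vanillate, (1S,4R,5S,6S,10R).

Remark (assumption): in step 2 the antipode of the chiral bisphosphine is the one that delivers boron to the enone face leading to (S)-4; both antipodes are commercial.

**Step 1**
Reactants: 1 3-ethoxycyclopent-2-en-1-one
Product: 3 3-isopropylcyclopent-2-en-1-one, via magnesium alkoxide 2 (not isolated)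
Conditions: i-PrMgCl, THF, 0 °C; then 1 M HCl, rt
Reagents that add atoms: isopropylmagnesium chloride, CC(C)[Mg]Cl
Why: Stork–Danheiser alkylative enone transposition, in which 1,2-addition to the vinylogous ester and acid-induced hydrolysis/dehydration of adduct 2 should give the β-isopropyl enone; no stereocentre is formed.

**Step 2**
Reactants: 3 3-isopropylcyclopent-2-en-1-one
Product: 5 (R)-3-hydroxy-3-isopropylcyclopentan-1-one, via tertiary boronate 4 (not isolated)
Conditions: B2pin2, CuCl (cat.), QuinoxP* (cat.), NaOt-Bu (cat.), MeOH, THF, rt; then NaBO3·4H2O, THF/H2O, rt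
Reagents that add atoms: bis(pinacolato)diboron, CC1(C)OB(OC1(C)C)B1OC(C)(C)C(C)(C)O1 (boron of 4); sodium perborate, [Na+].[O-]OB=O (oxygen of 5)
Why: Copper(I)-catalysed enantioselective conjugate borylation of a β-substituted cyclic enone, in which the chiral bisphosphine selects the enone face, followed by stereoretentive oxidation of the tertiary C–B bond, should set the C4 carbinol centre.

**Step 3**
Reactants: 5 (R)-3-hydroxy-3-isopropylcyclopentan-1-one
Product: 6 (R)-3-isopropyl-3-(triethylsilyloxy)cyclopentan-1-one
Conditions: TESOTf, 2,6-lutidine, CH2Cl2, −78 °C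
Reagents that add atoms: triethylsilyl trifluoromethanesulfonate, CC[Si](CC)(CC)OS(=O)(=O)C(F)(F)F
Why: Silylation of the tertiary alcohol with a silyl triflate masks the β-hydroxyl so that the ketone can be enolised in step 4 without retro-aldol cleavage; the stereocentre is untouched.

**Step 4**
Reactants: 6 (R)-3-isopropyl-3-(triethylsilyloxy)cyclopentan-1-one
Product: 8 (4R)-4-isopropyl-2-methyl-4-(triethylsilyloxy)cyclopentan-1-one (C2 epimers), via lithium enolate 7 (not isolated)
Conditions: LDA, THF, −78 °C; MeI, −78 → −40 °C
Reagents that add atoms: iodomethane, CI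
Why: Kinetic enolate alkylation, in which LDA should deprotonate the α-methylene remote from the fully substituted carbon and SN2 methylation of 7 installs C15; the new centre is inconsequential because it becomes sp2 in step 5.

**Step 5**
Reactants: 8 (4R)-4-isopropyl-2-methyl-4-(triethylsilyloxy)cyclopentan-1-one
Product: 10 (R)-4-hydroxy-4-isopropyl-2-methylcyclopent-2-en-1-one, via silyl enone 9 (not isolated)
Conditions: IBX, DMSO/PhF, 70 °C; filtration; then 48% aq HF, MeCN, 0 °C
Reagents that add atoms: none
Why: IBX dehydrogenation of the ketone through its more substituted enol can only introduce the C1=C5 double bond, because the other α-carbon has no β-hydrogen, and fluoride then cleaves the silyl ether; C4 is untouched.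

**Step 6**
Reactants: 10 (R)-4-hydroxy-4-isopropyl-2-methylcyclopent-2-en-1-one
Product: 12 siloxane keto alcohol (1α-CH2OH, 1β-CH3, 4α-iPr, O4–SiMe2–C6H2 bridge on the β face), via magnesium enolate 11 (not isolated)
Conditions: (i-PrO)Me2SiCH2MgCl (3 equiv, from ClCH2SiMe2(Oi-Pr) and Mg), CuBr·SMe2 (cat.), THF, −78 → 0 °C; then CH2O (g), −78 °C; aq NH4Cl
Reagents that add atoms: (isopropoxydimethylsilyl)methylmagnesium chloride, CC(C)O[Si](C)(C)C[Mg]Cl; formaldehyde, C=O
Why: Copper-catalysed conjugate addition of the hydroxymethyl-anion-equivalent Grignard reagent should occur cis to the C4 magnesium alkoxide and anti to the bulkier isopropyl group, with the alkoxide closing onto silicon, and the resulting siloxane enolate 11 is trapped by formaldehyde (aldol) on its convex face anti to the new C5 substituent, which sets C5 and the quaternary C1.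

**Step 7**
Reactants: 12 siloxane keto alcohol
Product: 13 siloxane keto aldehyde (C10 aldehyde on C1)
Conditions: DMP, NaHCO3, CH2Cl2, 0 °C → rt
Reagents that add atoms: none
Why: Dess–Martin oxidation of the neopentyl primary alcohol should give the non-enolisable β-keto aldehyde without touching the siloxane or any stereocentre.

**Step 8**
Reactants: 14 trimethyl(2-methylallyl)silane
Product: 16 pinacol (E)-[2-methyl-3-(trimethylsilyl)allyl]boronate, via allyllithium 15 (not isolated)
Conditions: s-BuLi, TMEDA, THF, −78 → −30 °C; then i-PrOBpin, −78 °C → rt; aq NH4Cl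
Reagents that add atoms: 2-isopropoxy-4,4,5,5-tetramethyl-1,3,2-dioxaborolane, CC(C)OB1OC(C)(C)C(C)(C)O1
Why: Deprotonation α to silicon and borylation of the allyl anion at the terminus remote from silicon should give the γ-silyl allylboronate, the silyl group sitting exo (anti to the CH2B terminus, avoiding allylic 1,3-strain) and hence E.

**Step 9**
Reactants: 13 siloxane keto aldehyde; 16 pinacol (E)-[2-methyl-3-(trimethylsilyl)allyl]boronate
Product: 17 anti-β-hydroxy allylsilane (C10–OH α as in the target, C9–SiMe3 anti to O-10, C7H2=C8(CH3) terminus)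
Conditions: toluene, 4 Å MS, rt → 50 °C; then N(CH2CH2OH)3 work-up
Reagents that add atoms: none
Why: Allylboration through a closed chair transition state is selective for the aldehyde over the ketone, the E-γ-silyl reagent fixes the anti C9/C10 relationship, and the aldehyde face is expected to follow polar Felkin–Anh control (attack anti to the C1–C2 acyl bond, past the small C15 methyl) to give the 10α-oxygen configuration.

**Step 10**
Reactants: 17 anti-β-hydroxy allylsilane
Product: 18 C10 tert-butyldimethylsilyl ether of 17
Conditions: TBSOTf, 2,6-lutidine, CH2Cl2, −78 → 0 °C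
Reagents that add atoms: tert-butyldimethylsilyl trifluoromethanesulfonate, CC(C)(C)[Si](C)(C)OS(=O)(=O)C(F)(F)F
Why: Silyl triflate protection of the hindered secondary alcohol blocks Peterson elimination of the β-hydroxy silane and keeps O-10 masked until the last step.

**Step 11**
Reactants: 18 C10 silyl ether (siloxane)
Product: 19 diol (C6H2OH on C5, free 4β-OH)
Conditions: 30% H2O2, KF, KHCO3, THF/MeOH, rt
Reagents that add atoms: hydrogen peroxide, OO
Why: Tamao–Fleming oxidation of the cyclic alkoxysilane replaces the C6–Si bond by C6–OH and frees the C4 hydroxyl, while the allylic C–SiMe3 bond is inert because that silicon carries no heteroatom.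

**Step 12**
Reactants: 19 diol
Product: 20 hydroxy aldehyde (C6 aldehyde on C5; C9-silyl allylsilane on C10)
Conditions: DMP, NaHCO3, CH2Cl2, 0 °C
Reagents that add atoms: none
Why: Dess–Martin oxidation converts only the primary alcohol, since the tertiary C4–OH cannot be oxidised, and the buffered conditions should avoid dehydration of the β-hydroxy aldehyde.

**Step 13**
Reactants: 20 hydroxy aldehyde
Product: 21 4β,6α-dihydroxy-10α-(tert-butyldimethylsilyloxy)dauc-8-en-2-one
Conditions: BF3·OEt2, CH2Cl2 (0.005 M), −78 °C; aq NaHCO3
Reagents that add atoms: none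
Why: BF3 activates the C6 aldehyde, the terminal alkene carbon C7 of the allylsilane attacks it anti to the C9–Si bond (anti-SE2′), and loss of Me3Si+ from the β-silyl cation moves the double bond to C8=C9. The closest known reaction type is the intramolecular Hosomi–Sakurai allylation (allylsilane-terminated carbonyl cyclisation). The seven-membered ring closes by 7-exo-trig attack on the carbonyl with the allylsilane reacting in the endo sense, so that C7, C8 and C9 all become ring atoms and the new olefin is necessarily cis in the ring. The only new stereocentre, C6, is controlled by the chair-like transition state of the forming trans-fused cycloheptene, in which the BF3-bound oxygen is pseudo-equatorial (α) because the pseudo-axial alternative clashes 1,3-diaxially with the axial C15 methyl group. The C9 silyl centre made anti to O-10 in step 9 is the matched one, since with C1 anti to silicon the C9–Si bond lies on the ring face opposite to the tethered aldehyde. The step needs aldehyde-over-ketone chemoselectivity and C7-over-C9 regioselectivity, which the much higher reactivity of the BF3-complexed aldehyde at −78 °C and the γ-selectivity inherent to allylsilanes should secure, while the silyl ether on O-10 blocks Peterson elimination.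

**Step 14**
Reactants: 22 vanillic acid
Product: 24 4-(tert-butyldimethylsilyloxy)-3-methoxybenzoic acid, via silyl ester 23 (not isolated)
Conditions: TBSCl, imidazole, DMF, rt; then AcOH/THF/H2O, rt
Reagents that add atoms: tert-butyldimethylsilyl chloride, CC(C)(C)[Si](C)(C)Cl
Why: Silylation of both acidic OH groups followed by selective hydrolysis of the labile silyl ester leaves the aryl silyl ether, a phenol protection that is removed together with the C10 silyl ether.

**Step 15**
Reactants: 21 4β,6α-dihydroxy-10α-(tert-butyldimethylsilyloxy)dauc-8-en-2-one; 24 4-(tert-butyldimethylsilyloxy)-3-methoxybenzoic acid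
Product: 25 bis-silyl ether of the target (O-10 and phenol as TBS ethers)
Conditions: EDC·HCl, DMAP, CH2Cl2, 0 °C → rt
Reagents that add atoms: none
Why: Steglich esterification acylates the only secondary alcohol, the tertiary C4–OH being unreactive, and C6 keeps its configuration because its C–O bond is not broken.

**Step 16**
Reactants: 25 bis-silyl ether of the target
Product: 26 target, 4β,10α-dihydroxy-6α-(4-hydroxy-3-methoxybenzoyloxy)dauc-8-en-2-one
Conditions: HF·pyridine, pyridine/THF, 0 °C → rt
Reagents that add atoms: none
Why: Fluoride-mediated desilylation cleaves both silyl ethers under buffered, non-basic conditions that should spare the β-hydroxy ketone, the allylic alcohol and the aryl ester.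

**Compound list**

1 | 3-ethoxycyclopent-2-en-1-one | CCOC1=CC(=O)CC1 | starting material
2 | chloromagnesium 3-ethoxy-1-isopropylcyclopent-2-en-1-olate | CCOC1=CC(O[Mg]Cl)(C(C)C)CC1 | intermediate
3 | 3-isopropylcyclopent-2-en-1-one | O=C1C=C(C(C)C)CC1 | intermediate
4 | (S)-3-isopropyl-3-(4,4,5,5-tetramethyl-1,3,2-dioxaborolan-2-yl)cyclopentan-1-one | O=C1C[C@@](B2OC(C)(C)C(C)(C)O2)(C(C)C)CC1 | intermediate
5 | (R)-3-hydroxy-3-isopropylcyclopentan-1-one | O=C1C[C@@](O)(C(C)C)CC1 | intermediate
6 | (R)-3-isopropyl-3-(triethylsilyloxy)cyclopentan-1-one | O=C1C[C@@](O[Si](CC)(CC)CC)(C(C)C)CC1 | intermediate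
7 | lithium enolate of 6 (enolised away from the silyloxy carbon) | [Li]OC1=CC[C@](O[Si](CC)(CC)CC)(C(C)C)C1 | intermediate
8 | (4R)-4-isopropyl-2-methyl-4-(triethylsilyloxy)cyclopentan-1-one, C2 epimers | O=C1C[C@@](O[Si](CC)(CC)CC)(C(C)C)CC1C | intermediate
9 | (R)-4-isopropyl-2-methyl-4-(triethylsilyloxy)cyclopent-2-en-1-one | O=C1C[C@@](O[Si](CC)(CC)CC)(C(C)C)C=C1C | intermediate
10 | (R)-4-hydroxy-4-isopropyl-2-methylcyclopent-2-en-1-one | O=C1C[C@@](O)(C(C)C)C=C1C | intermediate
11 | chloromagnesium C1=C2 enolate of the siloxane-bridged ketone (O4–SiMe2–C6H2 on the β face, 4α-iPr) | CC1=C(O[Mg]Cl)C[C@]2(C(C)C)O[Si](C)(C)C[C@H]12 | intermediate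
12 | siloxane keto alcohol: cyclopentan-2-one with 1β-CH3, 1α-CH2OH (C10), 4α-iPr, 5α-H; O-4 (β) and C6H2 (β) joined through SiMe2 as a cis-fused 1,2-oxasilolane | OC[C@@]1(C)C(=O)C[C@]2(C(C)C)O[Si](C)(C)C[C@H]12 | intermediate
13 | siloxane keto aldehyde: as 12 with CHO (C10) in place of CH2OH | O=C[C@@]1(C)C(=O)C[C@]2(C(C)C)O[Si](C)(C)C[C@H]12 | intermediate
14 | trimethyl(2-methylallyl)silane | C=C(C)C[Si](C)(C)C | starting material
15 | [2-methyl-1-(trimethylsilyl)allyl]lithium | C=C(C)C([Li])[Si](C)(C)C | intermediate
16 | 4,4,5,5-tetramethyl-2-[(E)-2-methyl-3-(trimethylsilyl)prop-2-en-1-yl]-1,3,2-dioxaborolane | C[Si](C)(C)/C=C(\C)CB1OC(C)(C)C(C)(C)O1 | intermediate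
17 | anti-β-hydroxy allylsilane: as 13 with C1–C10H(OH)–C9H(SiMe3)–C8(CH3)=C7H2; O-10 α as in the target, Si on C9 anti to O-10 | C=C(C)[C@@H]([Si](C)(C)C)[C@@H](O)[C@@]1(C)C(=O)C[C@]2(C(C)C)O[Si](C)(C)C[C@H]12 | intermediate
18 | 10-O-tert-butyldimethylsilyl ether of 17 | C=C(C)[C@@H]([Si](C)(C)C)[C@@H](O[Si](C)(C)C(C)(C)C)[C@@]1(C)C(=O)C[C@]2(C(C)C)O[Si](C)(C)C[C@H]12 | intermediate
19 | diol: cyclopentan-2-one with 1β-CH3, 1α side chain of 18, 4β-OH, 4α-iPr, 5β-CH2OH (C6) | C=C(C)[C@@H]([Si](C)(C)C)[C@@H](O[Si](C)(C)C(C)(C)C)[C@@]1(C)C(=O)C[C@@](O)(C(C)C)[C@@H]1CO | intermediate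
20 | hydroxy aldehyde: as 19 with 5β-CHO (C6) | C=C(C)[C@@H]([Si](C)(C)C)[C@@H](O[Si](C)(C)C(C)(C)C)[C@@]1(C)C(=O)C[C@@](O)(C(C)C)[C@@H]1C=O | intermediate
21 | (1S,4R,5S,6S,10R)-4β,6α-dihydroxy-10α-(tert-butyldimethylsilyloxy)dauc-8-en-2-one (trans-fused) | O[C@H]1CC(C)=C[C@@H](O[Si](C)(C)C(C)(C)C)[C@@]2(C)C(=O)C[C@@](O)(C(C)C)[C@H]12 | intermediate
22 | vanillic acid (4-hydroxy-3-methoxybenzoic acid) | COc1cc(C(=O)O)ccc1O | starting material
23 | tert-butyldimethylsilyl 4-(tert-butyldimethylsilyloxy)-3-methoxybenzoate | COc1cc(C(=O)O[Si](C)(C)C(C)(C)C)ccc1O[Si](C)(C)C(C)(C)C | intermediate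
24 | 4-(tert-butyldimethylsilyloxy)-3-methoxybenzoic acid | COc1cc(C(=O)O)ccc1O[Si](C)(C)C(C)(C)C | intermediate
25 | 6-O-[4-(tert-butyldimethylsilyloxy)-3-methoxybenzoyl] ester of 21 | COc1cc(C(=O)O[C@H]2CC(C)=C[C@@H](O[Si](C)(C)C(C)(C)C)[C@@]3(C)C(=O)C[C@@](O)(C(C)C)[C@H]23)ccc1O[Si](C)(C)C(C)(C)C | intermediate
26 | (1S,4R,5S,6S,10R)-4β,10α-dihydroxy-6α-(4-hydroxy-3-methoxybenzoyloxy)dauc-8-en-2-one | COc1cc(C(=O)O[C@H]2CC(C)=C[C@@H](O)[C@@]3(C)C(=O)C[C@@](O)(C(C)C)[C@H]23)ccc1O | target

**Step count and risks**

Total step count: 16. Longest linear sequence: 14 (steps 1–7, 9–13, 15, 16).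

Steps most likely to fail:

1. Step 13 (ring closure). The medium-ring closure may be slow, so that protodesilylation of the allylsilane, Lewis-acid-induced elimination of the β-silyloxy silane to a diene, or intermolecular oligomerisation could compete. Fallback, from 20 back to 21: bromodesilylation of the allylsilane with N-bromosuccinimide (CH2Cl2, propylene oxide, −78 °C) would occur with allylic transposition and give the primary allylic bromide aldehyde F1 (C7–Br, C8=C9). A samarium diiodide Barbier cyclisation (THF, −78 °C, high dilution), in which the allylsamarium reacts at its unsubstituted terminus C7 with the aldehyde in preference to the hindered ketone, would then return 21. This replaces the Lewis-acid SE2′ closure by a reductive organometallic one.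

2. Step 6 (three-component coupling). Addition to the β-carbon flanked by a quaternary centre may be sluggish, facial selectivity may be insufficient if the solvated alkoxide shields its own face, and the aldolate may lose formaldehyde by retro-aldol reaction. Fallback, from 10 back to 12: silylation of the tertiary alcohol with (bromomethyl)chlorodimethylsilane (Et3N, DMAP, CH2Cl2) would give the bromomethylsilyl ether F2. A 5-exo radical cyclisation (Bu3SnH, AIBN, benzene, 80 °C) delivers the CH2 group intramolecularly and therefore cis to O-4, and would give the siloxane ketone F3 (C1–H epimers). Thermodynamic silylation (TMSOTf, Et3N, CH2Cl2) would give the tetrasubstituted silyl enol ether F4, and a Mukaiyama aldol reaction with aqueous formaldehyde (Yb(OTf)3, THF/H2O) on the convex face would return 12.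

3. Step 9 (silyl-allylboration). The pinacol boronate may add only slowly to the neopentyl aldehyde, and the facial selectivity at C10 may be poor if a conformer with the two carbonyl groups syn competes with the polar Felkin–Anh one. Fallback, from 14 and 13 back to 17: allyllithium 15, generated as in step 8, would be trapped with triisopropyl borate and the product esterified with diisopropyl (S,S)-tartrate to give the tartrate allylboronate F5. This more reactive reagent adds at −78 °C → rt (toluene, 4 Å MS), and its own preference for the Re face of the aldehyde, the face needed here, would reinforce the substrate bias and return 17. Stereocontrol thus shifts from the substrate alone to double stereodifferentiation.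

**Further compounds**

F1 | step 13 | allylic bromide aldehyde: as 20 with C7H2Br–C8(CH3)=C9H–C10H(OTBS) in place of the allylsilane (olefin isomers) | BrCC(C)=C[C@@H](O[Si](C)(C)C(C)(C)C)[C@@]1(C)C(=O)C[C@@](O)(C(C)C)[C@@H]1C=O
F2 | step 6 | (R)-4-[(bromomethyl)dimethylsilyloxy]-4-isopropyl-2-methylcyclopent-2-en-1-one | O=C1C[C@@](O[Si](C)(C)CBr)(C(C)C)C=C1C
F3 | step 6 | siloxane ketone: as 12 with H in place of CH2OH on C1 (C1 epimers) | CC1C(=O)C[C@]2(C(C)C)O[Si](C)(C)C[C@H]12
F4 | step 6 | trimethylsilyl enol ether (C1=C2) of F3 | CC1=C(O[Si](C)(C)C)C[C@]2(C(C)C)O[Si](C)(C)C[C@H]12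
F5 | step 9 | diisopropyl (4S,5S)-2-[(E)-2-methyl-3-(trimethylsilyl)prop-2-en-1-yl]-1,3,2-dioxaborolane-4,5-dicarboxylate | C[Si](C)(C)/C=C(\C)CB1O[C@H](C(=O)OC(C)C)[C@@H](C(=O)OC(C)C)O1
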